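## The problem

Compound 45 is a linear trimer of 7,8,4′-trihydroxyflavans: C4 of the top unit is bonded to C6 of the middle unit, and C4 of the middle unit to C6 of the bottom unit. The bottom unit is a 2,3-cis-3,4-cis flavan-3,4-diol (2R,3R,4R); the middle and top units are 2,3-cis-3,4-trans 4-arylflavan-3-ols, so nine stereocentres in three separate pyran rings have to be set. Within one pyran ring the centres can steer each other: a C4 aryl group blocks one face of C3, and a C3 oxygen can hand a group to C2 on its own face. The rings are too far apart for one unit to control the next, so each unit needs its own source of absolute configuration. The A rings are pyrogallol-type (oxygen at C7 and C8, none at C5), which makes C6 only a moderate carbon nucleophile; the classical union of a flavan-4-yl cation with a second flavan is then prone to ether formation, C5/C6 mixtures and over-oligomerisation. Fragile features are the benzylic C4 hydroxyl of the bottom unit (ionised by acid, open to hydrogenolysis), the three catechols (air-sensitive once free) and the 2,3-cis arrangement, which is lost whenever C2 or C4 becomes cationic. The feature that opens the problem is that ring A of an upper unit (C4a to C8a, with oxygen on C7, C8 and C8a) is the aromatic tautomer of a cyclohex-3-ene-1,2-dione enol ether. C4a and O1 can therefore be the enol carbon and enol oxygen of cyclohexane-1,2-dione 17, and C2–C3–C4 the three carbons of an enal whose β-carbon already carries the lower flavan as an ordinary aryl group.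

## Retrosynthesis

**45 ⇒ 44 ⇒ 43 (protecting groups).** Ten O–benzyl bonds and the acetonide of the bottom diol are cut last. Benzyl ethers are chosen because one hydrogenolysis removes all of them and they tolerate the bases, hydrides and oxidants of the route; the acetonide ties up the benzylic C4–O bond until the end. The acetonide is removed first, on the benzylated compound 43, where the C4 cation is harder to form than in the free phenol. The hydrogenolysis of 44 must then spare the benzylic C4–OH.

**43 ⇒ 41 + 5 (C2–aryl of the top unit).** Cutting the C2–aryl bond leaves the lactol 41 and 4-benzyloxyphenylboronic acid 5. The neighbouring cuts are worse: O1–C2 would reopen the ring closed in the key step, and C2–C3 would call for an open-chain aldol. The forward reaction must deliver the aryl group to the face of the C3 oxygen (2,3-cis); this face is also the one away from the C4 aryl group, so tether and sterics point the same way.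

**41 ⇒ 40 ⇒ 39 (C3–O).** The C3 oxygen is cut back to the lactone 39. The lactone locks the ring, acidifies C3–H, and lets an oxaziridine approach the enolate anti to the C4 substituent (3,4-trans). Reduction with i-Bu2AlH then returns the lactol oxidation level at C2.

**39 ⇒ 38 ⇒ 36 ⇒ 35 (the benzo ring).** The dibenzylated catechol ring of 39 is traced to the catechol 38, and 38 to its non-aromatic tautomer, the 7,8-dione 37. The dione is one oxidation above the ketone 35, so only the C7–O bond has to be made. A direct SeO2 oxidation of 35 was weighed and set aside: with an enone it can dehydrogenate or attack the γ-positions C4 and C5, and it would leave an oxidant in contact with an electron-rich catechol. The oxidation is therefore split into kinetic α′-hydroxylation (36) and a Swern-type oxidation whose oxidant is consumed before the catechol appears.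

**35 ⇒ 34 (oxidation level of C2).** The enol lactone 35 comes from the lactol 34 by oxidation. This is done at once so that no later base meets a ring-opened hydroxy aldehyde.

**34 ⇒ 32 + 17 (key disconnection).** C4–C4a and O1–C2 are cut together. The precursors are the dimer-derived enal 32 and cyclohexane-1,2-dione 17, a six-carbon reagent that carries both future ring oxygens in the right places. Against a cut at C4–C6, this one makes the interflavan bond part of an ordinary cinnamaldehyde and moves all stereocontrol to a catalyst. The forward reaction must form one stereocentre (C4) under catalyst control and end as a lactol rather than as a carbocyclic aldol product.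

**32 ⇒ 30 + 14; 30 ⇒ 29 (the enal).** The Cβ–C6 bond is cut to the aryl bromide 30 and acrolein diethyl acetal 14 (Heck reaction), and the C–Br bond to the protected dimer 29. C6 is para to O1 and ortho to the C7 ether; C5 is hindered by the C4 substituent and para only to the twisted C8 ether. Bromination plus Heck coupling is preferred to formylation plus Wittig extension because it needs neither a strong Lewis acid nor an organolithium on a polybenzylated acetonide.

**29 ⇒ 28 ⇒ 26 ⇒ 25 ⇒ 24 ⇒ 23 ⇒ 21 ⇒ 20 ⇒ 19 ⇒ 16 + 17 (the middle unit).** The first interflavan bond is made by the same cycle, not by a cation–arene union, for the reason given under the problem. Steps 10 to 17 are the monomer-level rehearsal of steps 21 to 28; only the benzylation of the C3 hydroxyl (29) is added, so that the oxidations of the second cycle find no free alcohol.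

**16 ⇒ 13 ⇒ 12 ⇒ 11 (bottom unit, functionalised).** The enal 16 comes from the bromide 13 and this from the acetonide 12 of the all-cis diol 11, by the same bromination and Heck coupling.

**11 ⇒ 8 (the cis-diol on the hindered face).** Both C–O bonds at C3 and C4 are cut to the flav-3-ene 8. Osmylation would add anti to the C2 aryl group and give the wrong 2,3-relationship. The Woodward cis-hydroxylation is asked to place both oxygens on the face of the aryl group, by iodonium formation on the open face followed by two inversions.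

**8 ⇒ 7 ⇒ 6 ⇒ 4 + 5; 4 ⇒ 2 ⇒ 1 (C2 and the carbon skeleton).** The alkene comes from the flavanone 6 by reduction and dehydration. The C2–aryl bond of 6 is cut to the chromone 4 and boronic acid 5 (catalytic asymmetric conjugate addition, the only source of chirality for the bottom unit). The chromone is two steps from gallacetophenone 1.

## Roads not taken

**Alternative 1:** The cut is made on both sides of C2 of the middle unit (C2–C3 and C2–aryl). In the forward direction LiCHCl2 would insert a chloromethine carbon into the C–B bond of the C3 boronic ester A1, with C3 migrating from boron to carbon. 4-Benzyloxyphenylmagnesium bromide would then add to boron and its aryl group displace chloride, giving the open-chain C2 boronic ester A2. Oxidation of the C–B bond and closure of O1 onto the bromoarene would finish the pyran ring.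
- Merits: both bonds at C2 are formed under the control of a chiral diol on boron, a reaction type with a long record of high diastereoselectivity, and the B ring enters as a simple Grignard reagent.
- Weak points: A1 already contains the C4 methine that joins the two flavans, so the hardest bond and its configuration are pushed back to an earlier, unspecified stage. A2 is a β-benzyloxy boronic ester, a class prone to boron–oxygen elimination. After the first migration the chloride-bearing carbon is α to boron and, once the aryl group is on, benzylic to a 4-alkoxyphenyl ring that can ionise. The ring closure is a further C–O coupling.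
- Comparison: in the control of C2 this road stands on firmer ground than the chosen plan, whose C2 arylation is a proposal. The chosen plan sets against this a single catalytic step that makes the interflavan C4 centre with fixed regiochemistry, and it never handles a β-alkoxy boronate.

**Alternative 2:** The cut is C4–C4a of the middle unit. BF3·OEt2 or hexafluoroisopropanol would activate the trans-epoxide A3, and the 2,3-bis(benzyloxy)phenyl ether ring would attack C4 with inversion through the carbon that becomes C4a. This closes the pyran ring and gives the dimer A4 with its C3 hydroxyl free.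
- Merits: one step closes the ring, fixes the 3,4-trans relationship from the epoxide geometry and unveils the C3 hydroxyl without a separate oxidation. Per flavan unit it is clearly shorter than the cycle chosen here.
- Weak points: C4 of A3 is benzylic to the electron-rich bottom-unit ring, so the epoxide can open to a cation before the arene arrives; stereospecificity is then lost and hydride or aryl shift competes. A3 needs three defined centres assembled on the bottom unit, so the interflavan bond and its configuration again come from outside the key step. The cyclic carbonate of A3 and A4 has to survive the Lewis acid.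
- Comparison: if ionisation can be held back, this is the more economical road. The chosen plan pays with more steps, but its C4 configuration comes from a catalyst and not from the lifetime of a benzylic cation, and ring A is built, so no position on it has to be selected in the ring-forming step.

**Alternative 3:** The cut is O1–C2 (with C3–O) of the top unit. Zn(OAc)2 would assist departure of the C2 mesylate of the dihydrobenzofuran A5 with participation of the ring oxygen, and acetate would then attack C3. O1–C2 and C3–OAc are formed and the five-membered ring grows to the pyran ring of A6.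
- Merits: two inversions of known sense give the 2,3-cis relationship stereospecifically, the C3 oxygen arrives protected, and the conditions are mild enough for the trimer stage.
- Weak points: A5 must already carry three contiguous centres and the whole dimer at the future C4, so the stereochemical problem is moved rather than solved. The mesylate is benzylic, which is why the B ring is worn as an electron-poor pivalate, and this costs a separate deprotection. Acetate can also return to the benzylic carbon without ring growth, or elimination can intervene.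
- Comparison: for the 2,3-cis relationship this road rests on a better-understood type of neighbouring-group chemistry than the directed arylation proposed here. The chosen plan offers in exchange the catalytic creation of C4 together with ring A and one uniform benzyl protecting scheme.

Key step: step 21

## Route

Names: "B" is the 6-yl residue of compound 12 (the all-cis bottom unit as its 3,4-acetonide). "MB" is the 6-yl residue of compound 29, a 2,3-cis-3,4-trans (2R,3R) middle unit with its C3 hydroxyl benzylated and carrying B at C4. New rings are numbered as chromans.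

Assumption: the (R)-pyridine-oxazoline ligand in step 3 and the (S)-prolinol silyl ether in steps 10 and 21 are taken to give the configurations drawn (addition to the enal face remote from the diarylmethyl group); should a sense prove opposite, the mirror-image catalyst is used.

Step 1
Reactants: 1 gallacetophenone
Product: 2 1-[3,4-bis(benzyloxy)-2-hydroxyphenyl]ethanone
Conditions: BnBr (2.1 equiv), K2CO3, acetone, reflux
Reagents that add atoms: benzyl bromide BrCc1ccccc1
Why: Williamson etherification; the C2 hydroxyl is hydrogen-bonded to the ketone and the least nucleophilic, so a limited amount of BnBr should leave it free.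

Step 2
Reactants: 2 1-[3,4-bis(benzyloxy)-2-hydroxyphenyl]ethanone
Product: 4 7,8-bis(benzyloxy)-4H-chromen-4-one, via enaminone 3 (not isolated)
Conditions: Me2NCH(OMe)2, toluene, 100 °C; then conc. HCl, CH2Cl2, 40 °C
Reagents that add atoms: N,N-dimethylformamide dimethyl acetal COC(OC)N(C)C
Why: Enaminone condensation at the acetyl methyl group, then acid-promoted addition–elimination by the phenol with loss of dimethylamine (standard chromone synthesis).

Step 3
Reactants: 4 7,8-bis(benzyloxy)-4H-chromen-4-one; 5 4-(benzyloxy)phenylboronic acid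
Product: 6 (2S)-7,8-bis(benzyloxy)-2-[4-(benzyloxy)phenyl]chroman-4-one
Conditions: Pd(OCOCF3)2 (5 mol %), (R)-4-tert-butyl-2-(pyridin-2-yl)-4,5-dihydrooxazole (6 mol %), NH4PF6, H2O, ClCH2CH2Cl, 60 °C
Reagents that add atoms: none
Why: Asymmetric conjugate addition of an arylboronic acid to a chromone under divalent-palladium/pyridine-oxazoline catalysis; the ligand-bound aryl–palladium species adds to one face of C2=C3 and water protonates the palladium enolate, which should set C2 as S.

Step 4
Reactants: 6 (2S)-flavanone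
Product: 7 (2S,4S)-7,8-bis(benzyloxy)-2-[4-(benzyloxy)phenyl]chroman-4-ol (2,4-cis)
Conditions: NaBH4, THF/MeOH, 0 °C
Reagents that add atoms: none
Why: Hydride reduction of the ketone, expected from the axial direction to give the 2,4-cis alcohol; the C4 configuration is of no consequence because it is removed in step 5.

Step 5
Reactants: 7 (2S,4S)-flavan-4-ol
Product: 8 (2S)-7,8-bis(benzyloxy)-2-[4-(benzyloxy)phenyl]-2H-chromene
Conditions: pyridinium p-toluenesulfonate (cat.), toluene, 4 Å sieves, 80 °C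
Reagents that add atoms: none
Why: Acid-catalysed dehydration through the benzylic cation stabilised by the C7 ether and O1; C2 is not touched.

Step 6
Reactants: 8 (2S)-flav-3-ene
Product: 11 (2R,3R,4R)-7,8-bis(benzyloxy)-2-[4-(benzyloxy)phenyl]chroman-3,4-diol, via trans-iodoacetate 9 (not isolated), via cis-hydroxy acetate 10 (not isolated)
Conditions: I2, AgOAc, AcOH, rt, dark; then H2O, 50 °C; then K2CO3, MeOH, rt
Reagents that add atoms: silver acetate CC(=O)[O-].[Ag+]
Why: Woodward cis-hydroxylation: the iodonium ion should form on the face away from the C2 aryl group, acetate opens it at benzylic C4, and the acetoxy group then displaces iodide at C3 with inversion to a cis-fused dioxolanylium ion that water opens. Both oxygens therefore end on the face of the aryl group (2,3-cis-3,4-cis), and methanolysis frees the diol.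

Step 7
Reactants: 11 all-cis diol
Product: 12 3,4-O-isopropylidene acetal of 11 (H–B)
Conditions: Me2C(OMe)2, pyridinium p-toluenesulfonate (cat.), CH2Cl2, rt
Reagents that add atoms: 2,2-dimethoxypropane COC(C)(C)OC
Why: Acetal exchange onto a cis-1,2-diol gives the cis-fused dioxolane under weak acid.

Step 8
Reactants: 12 acetonide H–B
Product: 13 6-bromo derivative of 12 (Br–B)
Conditions: NBS, DMF, 0 °C, dark
Reagents that add atoms: N-bromosuccinimide O=C1CCC(=O)N1Br
Why: Electrophilic aromatic bromination at C6, which is para to O1 and ortho to the C7 ether; C5 is peri to C4 and para only to the twisted C8 ether.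

Step 9
Reactants: 13 bromide Br–B; 14 acrolein diethyl acetal
Product: 16 (E)-3-B-prop-2-enal, via enal diethyl acetal 15 (not isolated)
Conditions: Pd(OAc)2 (5 mol %), n-Bu4NOAc, K2CO3, KCl, DMF, 90 °C; then 1 M HCl, THF, 0 °C
Reagents that add atoms: water O
Why: Heck reaction at the terminal carbon of the acrolein acetal with syn β-hydride elimination to the (E)-alkene; brief cold acid hydrolyses the allylic diethyl acetal much faster than the cyclic acetonide.

Step 10
Reactants: 16 (E)-3-B-prop-2-enal; 17 cyclohexane-1,2-dione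
Product: 19 (4R)-4-B-2-hydroxy-2,3,4,5,6,7-hexahydro-8H-chromen-8-one, via Michael adduct aldehyde 18 (not isolated)
Conditions: (S)-2-[diphenyl(trimethylsilyloxy)methyl]pyrrolidine (20 mol %), PhCO2H (20 mol %), CH2Cl2, 0 °C to rt
Reagents that add atoms: none
Why: Iminium-catalysed Michael addition–hemiacetalisation, the monomer-level rehearsal of step 21: the enol carbon of 17 adds to the β-carbon on the iminium face left open by the catalyst (C4 set as R) and the enol oxygen closes the lactol; the anomeric centre is left as a mixture.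

Step 11
Reactants: 19 lactol
Product: 20 (4R)-4-B-3,4,6,7-tetrahydro-2H-chromene-2,8(5H)-dione
Conditions: PhI(OAc)2, TEMPO (10 mol %), CH2Cl2, rt
Reagents that add atoms: none
Why: Oxoammonium-mediated oxidation of a lactol to the lactone; the ring is thereby locked against opening in the basic steps that follow.

Step 12
Reactants: 20 enol lactone ketone
Product: 21 (4R)-4-B-7-hydroxy-3,4,6,7-tetrahydro-2H-chromene-2,8(5H)-dione (C7 epimers)
Conditions: KN(SiMe3)2, THF, −78 °C; then 2-(phenylsulfonyl)-3-phenyloxaziridine, −78 °C; aq. NH4Cl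
Reagents that add atoms: 2-(phenylsulfonyl)-3-phenyloxaziridine O=S(=O)(c1ccccc1)N1OC1c1ccccc1
Why: Kinetic α′-deprotonation of the cross-conjugated ketone at C7 and electrophilic hydroxylation of the enolate by the N-sulfonyloxaziridine; the C7 configuration is irrelevant.

Step 13
Reactants: 21 acyloin
Product: 23 (4R)-4-B-7,8-dihydroxychroman-2-one, via trione 22 (not isolated)
Conditions: DMSO, (CF3CO)2O, CH2Cl2, −78 °C; then Et3N, −78 °C to rt
Reagents that add atoms: none
Why: Swern-type oxidation of the acyloin gives the 7,8-dione, a non-aromatic tautomer of the catechol, which should enolise twice on warming with Et3N; the oxidant is spent before the electron-rich catechol appears.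

Step 14
Reactants: 23 catechol lactone
Product: 24 (4R)-4-B-7,8-bis(benzyloxy)chroman-2-one
Conditions: BnBr, K2CO3, dry DMF, rt, argon
Reagents that add atoms: benzyl bromide BrCc1ccccc1
Why: Williamson etherification of both phenols under anhydrous conditions that leave the aryl lactone closed.

Step 15
Reactants: 24 dibenzyl lactone
Product: 25 (3R,4R)-4-B-7,8-bis(benzyloxy)-3-hydroxychroman-2-one (3,4-trans)
Conditions: KN(SiMe3)2, THF, −78 °C; then 2-(phenylsulfonyl)-3-phenyloxaziridine; aq. NH4Cl
Reagents that add atoms: 2-(phenylsulfonyl)-3-phenyloxaziridine O=S(=O)(c1ccccc1)N1OC1c1ccccc1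
Why: Lactone enolate hydroxylation; the oxaziridine should approach anti to the pseudoaxial C4 aryl group, which sets C3 trans to C4.

Step 16
Reactants: 25 hydroxy lactone
Product: 26 (3R,4R)-4-B-7,8-bis(benzyloxy)chroman-2,3-diol (anomer mixture)
Conditions: i-Bu2AlH (2.5 equiv), CH2Cl2, −78 °C; aq. KNaC4H4O6
Reagents that add atoms: none
Why: Partial reduction of an aryl lactone to the lactol at low temperature; the C3 alkoxide formed first consumes one hydride and the tetrahedral aluminate holds the lactol stage.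

Step 17
Reactants: 26 lactol diol; 5 4-(benzyloxy)phenylboronic acid
Product: 28 (2R,3R,4R)-4-B-7,8-bis(benzyloxy)-2-[4-(benzyloxy)phenyl]chroman-3-ol (2,3-cis-3,4-trans), via cyclic boronate 27 (not isolated)
Conditions: 5 (1.5 equiv), 4 Å sieves, CH2Cl2, rt; then BF3·OEt2, −40 to 0 °C
Reagents that add atoms: none
Why: Proposed new method: the cis-2,3-diol anomer of the lactol condenses with the boronic acid to a cyclic boronate, BF3 ionises the anomeric C2–O bond to an oxocarbenium ion that stays tethered through C3–O–B, and the electron-rich aryl group migrates from the now tetracoordinate boron to C2 on the face of the C3 oxygen, which is also the face away from the C4 aryl group, so the 2,3-cis product should result; the closest known reaction types are the hydroxyl-directed boronate arylation of N-acyliminium ions derived from 3-hydroxy-2-alkoxypyrrolidines and the Lewis-acid-promoted transfer of aryl groups from boron to oxocarbenium ions of chromene acetals and mixed acetals.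

Step 18
Reactants: 28 dimer flavan-3-ol
Product: 29 3-O-benzyl ether of 28 (H–MB, protected dimer)
Conditions: NaH, BnBr, n-Bu4NI (cat.), DMF, 0 °C to rt
Reagents that add atoms: benzyl bromide BrCc1ccccc1
Why: Williamson etherification of the only free hydroxyl, so that the oxidations of the second cycle meet no alcohol.

Step 19
Reactants: 29 protected dimer H–MB
Product: 30 6-bromo derivative of 29 (Br–MB)
Conditions: NBS, DMF, 0 °C, dark
Reagents that add atoms: N-bromosuccinimide O=C1CCC(=O)N1Br
Why: Electrophilic aromatic bromination; C6 of the middle unit is the only unhindered position activated by two ring oxygens (para to O1, ortho to the C7 ether), since C6 of the bottom unit is now substituted and the B rings are singly activated.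

Step 20
Reactants: 30 bromide Br–MB; 14 acrolein diethyl acetal
Product: 32 (E)-3-MB-prop-2-enal, via enal diethyl acetal 31 (not isolated)
Conditions: Pd(OAc)2 (5 mol %), n-Bu4NOAc, K2CO3, KCl, DMF, 90 °C; then 1 M HCl, THF, 0 °C
Reagents that add atoms: water O
Why: Heck reaction and acetal hydrolysis as in step 9; the (E)-geometry follows from syn β-hydride elimination.

Step 21
Reactants: 32 (E)-3-MB-prop-2-enal; 17 cyclohexane-1,2-dione
Product: 34 (4R)-4-MB-2-hydroxy-2,3,4,5,6,7-hexahydro-8H-chromen-8-one, via Michael adduct aldehyde 33 (not isolated)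
Conditions: (S)-2-[diphenyl(trimethylsilyloxy)methyl]pyrrolidine (20 mol %), PhCO2H (20 mol %), CH2Cl2, 0 °C to rt
Reagents that add atoms: none
Why: The catalyst condenses with enal 32 to an (E)-iminium ion, the enol of 17 adds through carbon to the β-carbon (C4–C4a), the enamine is hydrolysed to aldehyde 33, the dione part re-enolises to the conjugated diosphenol, and its hydroxyl adds to the aldehyde to close the lactol (O1–C2). The closest known reaction type is the secondary-amine-catalysed Michael addition–hemiacetalisation of cyclic 1,3- and 1,2-diones with β-aryl enals. The pyran ring closes by 6-exo-trig addition of the enol oxygen to the aldehyde carbonyl. C4 is the only stereocentre of consequence: the diphenyl(silyloxy)methyl group shields one face of the iminium ion, so the enol should add to the opposite (Si) face and give 4R under catalyst control, the existing centres being five or more bonds away, while the anomeric C2 forms as a mixture and is erased in step 22. The step needs 1,4- over 1,2-addition, C- over O-alkylation of the enol, and hemiacetalisation over aldol closure of the enamine onto the distal ketone to a bicyclo[3.2.1]octane. The first two follow from the soft, conjugated iminium acceptor. The third is favoured because the acid co-catalyst speeds enamine hydrolysis and because re-enolisation makes C4a trigonal, which rules out the bridged aldol product and holds the enol oxygen next to the aldehyde chain. The ortho-benzyloxy group on the β-aryl ring adds steric pressure against the compact aldol transition state.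

Step 22
Reactants: 34 lactol
Product: 35 (4R)-4-MB-3,4,6,7-tetrahydro-2H-chromene-2,8(5H)-dione
Conditions: PhI(OAc)2, TEMPO (10 mol %), CH2Cl2, rt
Reagents that add atoms: none
Why: Oxoammonium-mediated lactol-to-lactone oxidation as in step 11.

Step 23
Reactants: 35 enol lactone ketone
Product: 36 (4R)-4-MB-7-hydroxy-3,4,6,7-tetrahydro-2H-chromene-2,8(5H)-dione (C7 epimers)
Conditions: KN(SiMe3)2, THF, −78 °C; then 2-(phenylsulfonyl)-3-phenyloxaziridine, −78 °C; aq. NH4Cl
Reagents that add atoms: 2-(phenylsulfonyl)-3-phenyloxaziridine O=S(=O)(c1ccccc1)N1OC1c1ccccc1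
Why: Kinetic α′-enolate hydroxylation at C7 as in step 12.

Step 24
Reactants: 36 acyloin
Product: 38 (4R)-4-MB-7,8-dihydroxychroman-2-one, via trione 37 (not isolated)
Conditions: DMSO, (CF3CO)2O, CH2Cl2, −78 °C; then Et3N, −78 °C to rt
Reagents that add atoms: none
Why: Swern-type oxidation to the 7,8-dione and tautomerisation to the catechol as in step 13; this completes ring A of the top unit.

Step 25
Reactants: 38 catechol lactone
Product: 39 (4R)-4-MB-7,8-bis(benzyloxy)chroman-2-one
Conditions: BnBr, K2CO3, dry DMF, rt, argon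
Reagents that add atoms: benzyl bromide BrCc1ccccc1
Why: Williamson etherification of both phenols as in step 14.

Step 26
Reactants: 39 dibenzyl lactone
Product: 40 (3R,4R)-4-MB-7,8-bis(benzyloxy)-3-hydroxychroman-2-one (3,4-trans)
Conditions: KN(SiMe3)2, THF, −78 °C; then 2-(phenylsulfonyl)-3-phenyloxaziridine; aq. NH4Cl
Reagents that add atoms: 2-(phenylsulfonyl)-3-phenyloxaziridine O=S(=O)(c1ccccc1)N1OC1c1ccccc1
Why: Lactone enolate hydroxylation anti to the C4 aryl group as in step 15, setting C3 of the top unit.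

Step 27
Reactants: 40 hydroxy lactone
Product: 41 (3R,4R)-4-MB-7,8-bis(benzyloxy)chroman-2,3-diol (anomer mixture)
Conditions: i-Bu2AlH (2.5 equiv), CH2Cl2, −78 °C; aq. KNaC4H4O6
Reagents that add atoms: none
Why: Partial reduction of the aryl lactone to the lactol as in step 16.

Step 28
Reactants: 41 lactol diol; 5 4-(benzyloxy)phenylboronic acid
Product: 43 protected trimer with free top C3 hydroxyl (2,3-cis-3,4-trans top unit), via cyclic boronate 42 (not isolated)
Conditions: 5 (1.5 equiv), 4 Å sieves, CH2Cl2, rt; then BF3·OEt2, −40 to 0 °C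
Reagents that add atoms: none
Why: Proposed new method: as in step 17, the cyclic boronate of the cis-2,3-diol anomer is ionised at C2 by BF3 and the aryl group migrates from boron, held on the C3 oxygen, to the same face of the oxocarbenium ion, away from the C4 aryl group, which should set C2 of the top unit cis to C3; the closest known reaction types are the hydroxyl-directed boronate arylation of N-acyliminium ions and the Lewis-acid-promoted boron-to-carbon aryl transfer to oxocarbenium ions of chromene acetals and mixed acetals.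

Step 29
Reactants: 43 protected trimer
Product: 44 trimer deca-benzyl ether with free bottom 3,4-diol
Conditions: AcOH/THF/H2O (3:1:1), 45 °C
Reagents that add atoms: none
Why: Acetal hydrolysis through the dialkoxycarbenium ion at the acetonide carbon; the weak acid should leave the benzylic C4–O bond and the interflavan bonds alone.

Step 30
Reactants: 44 deca-benzyl ether
Product: 45 target trimer
Conditions: H2 (1 atm), Pd(OH)2/C, THF/MeOH, rt
Reagents that add atoms: none
Why: Hydrogenolysis of ten aryl benzyl ethers under neutral conditions, which cleave far faster than the secondary benzylic C4–OH or the doubly benzylic C–C bonds.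

## Compound list

1 | gallacetophenone, 1-(2,3,4-trihydroxyphenyl)ethanone | CC(=O)c1ccc(O)c(O)c1O | starting material
2 | 1-[3,4-bis(benzyloxy)-2-hydroxyphenyl]ethanone | CC(=O)c1ccc(OCc2ccccc2)c(OCc2ccccc2)c1O | intermediate
3 | (E)-1-[3,4-bis(benzyloxy)-2-hydroxyphenyl]-3-(dimethylamino)prop-2-en-1-one | CN(C)/C=C/C(=O)c1ccc(OCc2ccccc2)c(OCc2ccccc2)c1O | intermediate
4 | 7,8-bis(benzyloxy)-4H-chromen-4-one | O=c1ccoc2c1ccc(OCc1ccccc1)c2OCc1ccccc1 | intermediate
5 | 4-(benzyloxy)phenylboronic acid | OB(O)c1ccc(OCc2ccccc2)cc1 | starting material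
6 | (2S)-7,8-bis(benzyloxy)-2-[4-(benzyloxy)phenyl]chroman-4-one | O=C1C[C@@H](c2ccc(OCc3ccccc3)cc2)Oc2c1ccc(OCc1ccccc1)c2OCc1ccccc1 | intermediate
7 | (2S,4S)-7,8-bis(benzyloxy)-2-[4-(benzyloxy)phenyl]chroman-4-ol (2,4-cis) | O[C@H]1C[C@@H](c2ccc(OCc3ccccc3)cc2)Oc2c1ccc(OCc1ccccc1)c2OCc1ccccc1 | intermediate
8 | (2S)-7,8-bis(benzyloxy)-2-[4-(benzyloxy)phenyl]-2H-chromene | C1=C[C@@H](c2ccc(OCc3ccccc3)cc2)Oc2c1ccc(OCc1ccccc1)c2OCc1ccccc1 | intermediate
9 | 4-acetoxy-7,8-bis(benzyloxy)-2-[4-(benzyloxy)phenyl]-3-iodochroman, iodine trans to the C2 aryl and to the C4 acetoxy group | CC(=O)O[C@H]1[C@H](I)[C@@H](c2ccc(OCc3ccccc3)cc2)Oc2c1ccc(OCc1ccccc1)c2OCc1ccccc1 | intermediate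
10 | all-cis 3-acetoxy-7,8-bis(benzyloxy)-2-[4-(benzyloxy)phenyl]chroman-4-ol (the 4-acetate may accompany it) | O[C@H]1[C@@H](OC(C)=O)[C@@H](c2ccc(OCc3ccccc3)cc2)Oc2c1ccc(OCc1ccccc1)c2OCc1ccccc1 | intermediate
11 | (2R,3R,4R)-7,8-bis(benzyloxy)-2-[4-(benzyloxy)phenyl]chroman-3,4-diol (2,3-cis-3,4-cis) | O[C@H]1[C@@H](O)[C@@H](c2ccc(OCc3ccccc3)cc2)Oc2c1ccc(OCc1ccccc1)c2OCc1ccccc1 | intermediate
12 | 3,4-O-isopropylidene acetal of 11 (H–B) | c3cc4c(c(OCc5ccccc5)c3OCc5ccccc5)O[C@H](c3ccc(OCc5ccccc5)cc3)[C@H](O6)[C@@H]4OC6(C)C | intermediate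
13 | 6-bromo derivative of 12 (Br–B) | Brc3cc4c(c(OCc5ccccc5)c3OCc5ccccc5)O[C@H](c3ccc(OCc5ccccc5)cc3)[C@H](O6)[C@@H]4OC6(C)C | intermediate
14 | acrolein diethyl acetal (3,3-diethoxyprop-1-ene) | C=CC(OCC)OCC | starting material
15 | (E)-3-B-prop-2-enal diethyl acetal | CCOC(OCC)/C=C/c3cc4c(c(OCc5ccccc5)c3OCc5ccccc5)O[C@H](c3ccc(OCc5ccccc5)cc3)[C@H](O6)[C@@H]4OC6(C)C | intermediate
16 | (E)-3-B-prop-2-enal | O=C/C=C/c3cc4c(c(OCc5ccccc5)c3OCc5ccccc5)O[C@H](c3ccc(OCc5ccccc5)cc3)[C@H](O6)[C@@H]4OC6(C)C | intermediate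
17 | cyclohexane-1,2-dione | O=C1CCCCC1=O | starting material
18 | (3R)-3-B-3-(2-hydroxy-3-oxocyclohex-1-en-1-yl)propanal | O=CC[C@@H](c3cc4c(c(OCc5ccccc5)c3OCc5ccccc5)O[C@H](c3ccc(OCc5ccccc5)cc3)[C@H](O6)[C@@H]4OC6(C)C)C1=C(O)C(=O)CCC1 | intermediate
19 | (4R)-4-B-2-hydroxy-2,3,4,5,6,7-hexahydro-8H-chromen-8-one (anomers) | OC1C[C@@H](c3cc4c(c(OCc5ccccc5)c3OCc5ccccc5)O[C@H](c3ccc(OCc5ccccc5)cc3)[C@H](O6)[C@@H]4OC6(C)C)C2=C(O1)C(=O)CCC2 | intermediate
20 | (4R)-4-B-3,4,6,7-tetrahydro-2H-chromene-2,8(5H)-dione | O=C1C[C@@H](c3cc4c(c(OCc5ccccc5)c3OCc5ccccc5)O[C@H](c3ccc(OCc5ccccc5)cc3)[C@H](O6)[C@@H]4OC6(C)C)C2=C(O1)C(=O)CCC2 | intermediate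
21 | (4R)-4-B-7-hydroxy-3,4,6,7-tetrahydro-2H-chromene-2,8(5H)-dione (C7 epimers) | O=C1C[C@@H](c3cc4c(c(OCc5ccccc5)c3OCc5ccccc5)O[C@H](c3ccc(OCc5ccccc5)cc3)[C@H](O6)[C@@H]4OC6(C)C)C2=C(O1)C(=O)C(O)CC2 | intermediate
22 | (4R)-4-B-3,4,5,6-tetrahydro-2H-chromene-2,7,8-trione | O=C1C[C@@H](c3cc4c(c(OCc5ccccc5)c3OCc5ccccc5)O[C@H](c3ccc(OCc5ccccc5)cc3)[C@H](O6)[C@@H]4OC6(C)C)C2=C(O1)C(=O)C(=O)CC2 | intermediate
23 | (4R)-4-B-7,8-dihydroxychroman-2-one | O=C1C[C@@H](c3cc4c(c(OCc5ccccc5)c3OCc5ccccc5)O[C@H](c3ccc(OCc5ccccc5)cc3)[C@H](O6)[C@@H]4OC6(C)C)c2ccc(O)c(O)c2O1 | intermediate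
24 | (4R)-4-B-7,8-bis(benzyloxy)chroman-2-one | O=C1C[C@@H](c3cc4c(c(OCc5ccccc5)c3OCc5ccccc5)O[C@H](c3ccc(OCc5ccccc5)cc3)[C@H](O6)[C@@H]4OC6(C)C)c2ccc(OCc5ccccc5)c(OCc5ccccc5)c2O1 | intermediate
25 | (3R,4R)-4-B-7,8-bis(benzyloxy)-3-hydroxychroman-2-one (3,4-trans) | O=C1[C@H](O)[C@@H](c3cc4c(c(OCc5ccccc5)c3OCc5ccccc5)O[C@H](c3ccc(OCc5ccccc5)cc3)[C@H](O6)[C@@H]4OC6(C)C)c2ccc(OCc5ccccc5)c(OCc5ccccc5)c2O1 | intermediate
26 | (3R,4R)-4-B-7,8-bis(benzyloxy)chroman-2,3-diol (3,4-trans, anomers) | OC1[C@H](O)[C@@H](c3cc4c(c(OCc5ccccc5)c3OCc5ccccc5)O[C@H](c3ccc(OCc5ccccc5)cc3)[C@H](O6)[C@@H]4OC6(C)C)c2ccc(OCc5ccccc5)c(OCc5ccccc5)c2O1 | intermediate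
27 | cyclic 4-(benzyloxy)phenylboronate of the 2,3-cis anomer of 26 | B1(c2ccc(OCc5ccccc5)cc2)O[C@H]2Oc7c(OCc5ccccc5)c(OCc5ccccc5)ccc7[C@H](c3cc4c(c(OCc5ccccc5)c3OCc5ccccc5)O[C@H](c3ccc(OCc5ccccc5)cc3)[C@H](O6)[C@@H]4OC6(C)C)[C@H]2O1 | intermediate
28 | (2R,3R,4R)-4-B-7,8-bis(benzyloxy)-2-[4-(benzyloxy)phenyl]chroman-3-ol (2,3-cis-3,4-trans) | c3cc4c(c(OCc5ccccc5)c3OCc5ccccc5)O[C@H](c3ccc(OCc5ccccc5)cc3)[C@H](O)[C@H]4c3cc4c(c(OCc5ccccc5)c3OCc5ccccc5)O[C@H](c3ccc(OCc5ccccc5)cc3)[C@H](O6)[C@@H]4OC6(C)C | intermediate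
29 | 3-O-benzyl ether of 28 (H–MB, protected dimer) | c3cc4c(c(OCc5ccccc5)c3OCc5ccccc5)O[C@H](c3ccc(OCc5ccccc5)cc3)[C@H](OCc5ccccc5)[C@H]4c3cc4c(c(OCc5ccccc5)c3OCc5ccccc5)O[C@H](c3ccc(OCc5ccccc5)cc3)[C@H](O6)[C@@H]4OC6(C)C | intermediate
30 | 6-bromo derivative of 29 (Br–MB) | Brc3cc4c(c(OCc5ccccc5)c3OCc5ccccc5)O[C@H](c3ccc(OCc5ccccc5)cc3)[C@H](OCc5ccccc5)[C@H]4c3cc4c(c(OCc5ccccc5)c3OCc5ccccc5)O[C@H](c3ccc(OCc5ccccc5)cc3)[C@H](O6)[C@@H]4OC6(C)C | intermediate
31 | (E)-3-MB-prop-2-enal diethyl acetal | CCOC(OCC)/C=C/c3cc4c(c(OCc5ccccc5)c3OCc5ccccc5)O[C@H](c3ccc(OCc5ccccc5)cc3)[C@H](OCc5ccccc5)[C@H]4c3cc4c(c(OCc5ccccc5)c3OCc5ccccc5)O[C@H](c3ccc(OCc5ccccc5)cc3)[C@H](O6)[C@@H]4OC6(C)C | intermediate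
32 | (E)-3-MB-prop-2-enal | O=C/C=C/c3cc4c(c(OCc5ccccc5)c3OCc5ccccc5)O[C@H](c3ccc(OCc5ccccc5)cc3)[C@H](OCc5ccccc5)[C@H]4c3cc4c(c(OCc5ccccc5)c3OCc5ccccc5)O[C@H](c3ccc(OCc5ccccc5)cc3)[C@H](O6)[C@@H]4OC6(C)C | intermediate
33 | (3R)-3-MB-3-(2-hydroxy-3-oxocyclohex-1-en-1-yl)propanal | O=CC[C@@H](c3cc4c(c(OCc5ccccc5)c3OCc5ccccc5)O[C@H](c3ccc(OCc5ccccc5)cc3)[C@H](OCc5ccccc5)[C@H]4c3cc4c(c(OCc5ccccc5)c3OCc5ccccc5)O[C@H](c3ccc(OCc5ccccc5)cc3)[C@H](O6)[C@@H]4OC6(C)C)C1=C(O)C(=O)CCC1 | intermediate
34 | (4R)-4-MB-2-hydroxy-2,3,4,5,6,7-hexahydro-8H-chromen-8-one (anomers) | OC1C[C@@H](c3cc4c(c(OCc5ccccc5)c3OCc5ccccc5)O[C@H](c3ccc(OCc5ccccc5)cc3)[C@H](OCc5ccccc5)[C@H]4c3cc4c(c(OCc5ccccc5)c3OCc5ccccc5)O[C@H](c3ccc(OCc5ccccc5)cc3)[C@H](O6)[C@@H]4OC6(C)C)C2=C(O1)C(=O)CCC2 | intermediate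
35 | (4R)-4-MB-3,4,6,7-tetrahydro-2H-chromene-2,8(5H)-dione | O=C1C[C@@H](c3cc4c(c(OCc5ccccc5)c3OCc5ccccc5)O[C@H](c3ccc(OCc5ccccc5)cc3)[C@H](OCc5ccccc5)[C@H]4c3cc4c(c(OCc5ccccc5)c3OCc5ccccc5)O[C@H](c3ccc(OCc5ccccc5)cc3)[C@H](O6)[C@@H]4OC6(C)C)C2=C(O1)C(=O)CCC2 | intermediate
36 | (4R)-4-MB-7-hydroxy-3,4,6,7-tetrahydro-2H-chromene-2,8(5H)-dione (C7 epimers) | O=C1C[C@@H](c3cc4c(c(OCc5ccccc5)c3OCc5ccccc5)O[C@H](c3ccc(OCc5ccccc5)cc3)[C@H](OCc5ccccc5)[C@H]4c3cc4c(c(OCc5ccccc5)c3OCc5ccccc5)O[C@H](c3ccc(OCc5ccccc5)cc3)[C@H](O6)[C@@H]4OC6(C)C)C2=C(O1)C(=O)C(O)CC2 | intermediate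
37 | (4R)-4-MB-3,4,5,6-tetrahydro-2H-chromene-2,7,8-trione | O=C1C[C@@H](c3cc4c(c(OCc5ccccc5)c3OCc5ccccc5)O[C@H](c3ccc(OCc5ccccc5)cc3)[C@H](OCc5ccccc5)[C@H]4c3cc4c(c(OCc5ccccc5)c3OCc5ccccc5)O[C@H](c3ccc(OCc5ccccc5)cc3)[C@H](O6)[C@@H]4OC6(C)C)C2=C(O1)C(=O)C(=O)CC2 | intermediate
38 | (4R)-4-MB-7,8-dihydroxychroman-2-one | O=C1C[C@@H](c3cc4c(c(OCc5ccccc5)c3OCc5ccccc5)O[C@H](c3ccc(OCc5ccccc5)cc3)[C@H](OCc5ccccc5)[C@H]4c3cc4c(c(OCc5ccccc5)c3OCc5ccccc5)O[C@H](c3ccc(OCc5ccccc5)cc3)[C@H](O6)[C@@H]4OC6(C)C)c2ccc(O)c(O)c2O1 | intermediate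
39 | (4R)-4-MB-7,8-bis(benzyloxy)chroman-2-one | O=C1C[C@@H](c3cc4c(c(OCc5ccccc5)c3OCc5ccccc5)O[C@H](c3ccc(OCc5ccccc5)cc3)[C@H](OCc5ccccc5)[C@H]4c3cc4c(c(OCc5ccccc5)c3OCc5ccccc5)O[C@H](c3ccc(OCc5ccccc5)cc3)[C@H](O6)[C@@H]4OC6(C)C)c2ccc(OCc5ccccc5)c(OCc5ccccc5)c2O1 | intermediate
40 | (3R,4R)-4-MB-7,8-bis(benzyloxy)-3-hydroxychroman-2-one (3,4-trans) | O=C1[C@H](O)[C@@H](c3cc4c(c(OCc5ccccc5)c3OCc5ccccc5)O[C@H](c3ccc(OCc5ccccc5)cc3)[C@H](OCc5ccccc5)[C@H]4c3cc4c(c(OCc5ccccc5)c3OCc5ccccc5)O[C@H](c3ccc(OCc5ccccc5)cc3)[C@H](O6)[C@@H]4OC6(C)C)c2ccc(OCc5ccccc5)c(OCc5ccccc5)c2O1 | intermediate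
41 | (3R,4R)-4-MB-7,8-bis(benzyloxy)chroman-2,3-diol (3,4-trans, anomers) | OC1[C@H](O)[C@@H](c3cc4c(c(OCc5ccccc5)c3OCc5ccccc5)O[C@H](c3ccc(OCc5ccccc5)cc3)[C@H](OCc5ccccc5)[C@H]4c3cc4c(c(OCc5ccccc5)c3OCc5ccccc5)O[C@H](c3ccc(OCc5ccccc5)cc3)[C@H](O6)[C@@H]4OC6(C)C)c2ccc(OCc5ccccc5)c(OCc5ccccc5)c2O1 | intermediate
42 | cyclic 4-(benzyloxy)phenylboronate of the 2,3-cis anomer of 41 | B1(c2ccc(OCc5ccccc5)cc2)O[C@H]2Oc7c(OCc5ccccc5)c(OCc5ccccc5)ccc7[C@H](c3cc4c(c(OCc5ccccc5)c3OCc5ccccc5)O[C@H](c3ccc(OCc5ccccc5)cc3)[C@H](OCc5ccccc5)[C@H]4c3cc4c(c(OCc5ccccc5)c3OCc5ccccc5)O[C@H](c3ccc(OCc5ccccc5)cc3)[C@H](O6)[C@@H]4OC6(C)C)[C@H]2O1 | intermediate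
43 | protected trimer: top unit 7,8,4′-tri-O-benzyl with free C3 hydroxyl (2,3-cis-3,4-trans), C4 bonded to MB | C(c5ccccc5)Oc1ccc([C@H]2Oc3c(ccc(OCc5ccccc5)c3OCc5ccccc5)[C@H](c3cc4c(c(OCc5ccccc5)c3OCc5ccccc5)O[C@H](c3ccc(OCc5ccccc5)cc3)[C@H](OCc5ccccc5)[C@H]4c3cc4c(c(OCc5ccccc5)c3OCc5ccccc5)O[C@H](c3ccc(OCc5ccccc5)cc3)[C@H](O6)[C@@H]4OC6(C)C)[C@H]2O)cc1 | intermediate
44 | trimer deca-benzyl ether with free bottom 3,4-diol and free top C3 hydroxyl | C(c5ccccc5)Oc1ccc([C@H]2Oc3c(ccc(OCc5ccccc5)c3OCc5ccccc5)[C@H](c3cc4c(c(OCc5ccccc5)c3OCc5ccccc5)O[C@H](c3ccc(OCc5ccccc5)cc3)[C@H](OCc5ccccc5)[C@H]4c3cc4c(c(OCc5ccccc5)c3OCc5ccccc5)O[C@H](c3ccc(OCc5ccccc5)cc3)[C@H](O)[C@@H]4O)[C@H]2O)cc1 | intermediate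
45 | CNP0140823.1, the 7,8,4′-trihydroxyflavan trimer (top and middle 2,3-cis-3,4-trans, bottom 2,3-cis-3,4-cis) | Oc1ccc([C@H]2Oc3c(ccc(O)c3O)[C@H](c3cc4c(c(O)c3O)O[C@H](c3ccc(O)cc3)[C@H](O)[C@H]4c3cc4c(c(O)c3O)O[C@H](c3ccc(O)cc3)[C@H](O)[C@@H]4O)[C@H]2O)cc1 | target

## Step count and least certain steps

Total: 30 steps. Longest linear sequence: 30 steps (1 to 45); 5, 14 and 17 are purchased.

**Step 17 (proposed method).** The aryl transfer from boron may not keep pace with ionisation at C2, so that the oxocarbenium ion is lost to elimination or to intermolecular capture, and BF3 may open the acetonide. Fallback with known reactions, setting out from lactone 25: 4-benzyloxyphenyllithium is added to the lactone at −78 °C to give the ring-opened (2R,3R)-hydroxy ketone F1. Zn(BH4)2 then reduces the ketone under chelation with the C3 hydroxyl to the anti-1,2-diol F2. Mitsunobu closure (PPh3, diisopropyl azodicarboxylate) of the phenol onto the benzylic carbinol with inversion gives the 2,3-cis flavan-3-ol and returns to the route at 28.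

**Step 28 (proposed method).** The same failure modes apply, with a more hindered and more valuable substrate. Fallback from lactone 40: addition of 4-benzyloxyphenyllithium gives the hydroxy ketone F3, chelation-controlled reduction with Zn(BH4)2 the anti-diol F4, and Mitsunobu closure with inversion at the benzylic carbon returns to the route at 43.

**Step 21 (key step).** The enamine formed after the Michael addition may close by aldol reaction onto the distal ketone faster than it is hydrolysed, diverting material to a bridged carbocycle. Iminium formation from the hindered, electron-rich enal may be slow enough for facial selectivity to erode through an uncatalysed pathway. Step 10 tests both points on the monomer. Fallback from bromide 30: Miyaura borylation (bis(pinacolato)diboron, PdCl2(dppf), KOAc) gives the dimer pinacol boronate F5. This is added to 7,8-bis(benzyloxy)coumarin F6 (from daphnetin and BnBr) under Rh(acac)(C2H4)2/(S)-SEGPHOS catalysis, an asymmetric Hayashi–Miyaura 1,4-addition to a coumarin. The product is the lactone 39, where the route is rejoined. The price is that such additions normally need one partner in large excess, and here the boron partner is the precious one.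

**Step 6.** The electrophilic iodine reagent may abstract hydride from C2 of the flavene (aromatisation to a flavylium ion) instead of adding. The iodonium ion may also form on both faces, or the benzylic C4–O bond may ionise and scramble the 3,4-relationship. Fallback from flavanone 6: soft enolisation (Me3SiOTf, Et3N) gives the silyl enol ether F7. Rubottom oxidation with dimethyldioxirane, anti to the aryl group, gives the trans-3-hydroxyflavanone F8. Mitsunobu reaction with 4-nitrobenzoic acid inverts C3 to the cis ester F9. NaBH4 then adds hydride anti to the axial acyloxy group to give the all-cis hydroxy ester F10, and K2CO3 in MeOH cleaves the ester, returning to the route at 11.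

**Step 23 (and its first run, step 12).** Deprotonation may lose its α′-selectivity and occur at the γ-positions, which would epimerise C4, or the base may attack the enol lactone. Fallback from 35: soft enolisation with Me3SiOTf and Et3N gives the cross-conjugated silyl dienol ether F11 without a free alkali enolate, and Rubottom oxidation with dimethyldioxirane followed by mild acid returns to the route at 36.

**Step 30.** Hydrogenolysis may continue into the benzylic C4–OH bond of the bottom unit once the para oxygen is free, or stop short as the polyphenol poisons the catalyst. Fallback from 43: the order of deprotection is reversed. Hydrogenolysis with the acetonide still in place, where the C4–O bond is held in the dioxolane, gives the phenolic acetonide F12. Aqueous acetic acid under argon then removes the acetonide and arrives at 45.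

## Further compounds

F1 | step 17 | (2R,3R)-3-B-3-[3,4-bis(benzyloxy)-2-hydroxyphenyl]-1-[4-(benzyloxy)phenyl]-2-hydroxypropan-1-one (may exist as its cyclic hemiketal) | O=C(c3ccc(OCc5ccccc5)cc3)[C@H](O)[C@@H](c3cc4c(c(OCc5ccccc5)c3OCc5ccccc5)O[C@H](c3ccc(OCc5ccccc5)cc3)[C@H](O6)[C@@H]4OC6(C)C)c1ccc(OCc5ccccc5)c(OCc5ccccc5)c1O
F2 | step 17 | anti-1,2-diol from F1: 3-B-3-[3,4-bis(benzyloxy)-2-hydroxyphenyl]-1-[4-(benzyloxy)phenyl]propane-1,2-diol | O[C@@H](c3ccc(OCc5ccccc5)cc3)[C@H](O)[C@@H](c3cc4c(c(OCc5ccccc5)c3OCc5ccccc5)O[C@H](c3ccc(OCc5ccccc5)cc3)[C@H](O6)[C@@H]4OC6(C)C)c1ccc(OCc5ccccc5)c(OCc5ccccc5)c1O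
F3 | step 28 | (2R,3R)-3-MB-3-[3,4-bis(benzyloxy)-2-hydroxyphenyl]-1-[4-(benzyloxy)phenyl]-2-hydroxypropan-1-one | O=C(c3ccc(OCc5ccccc5)cc3)[C@H](O)[C@@H](c3cc4c(c(OCc5ccccc5)c3OCc5ccccc5)O[C@H](c3ccc(OCc5ccccc5)cc3)[C@H](OCc5ccccc5)[C@H]4c3cc4c(c(OCc5ccccc5)c3OCc5ccccc5)O[C@H](c3ccc(OCc5ccccc5)cc3)[C@H](O6)[C@@H]4OC6(C)C)c1ccc(OCc5ccccc5)c(OCc5ccccc5)c1O
F4 | step 28 | anti-1,2-diol from F3 | O[C@@H](c3ccc(OCc5ccccc5)cc3)[C@H](O)[C@@H](c3cc4c(c(OCc5ccccc5)c3OCc5ccccc5)O[C@H](c3ccc(OCc5ccccc5)cc3)[C@H](OCc5ccccc5)[C@H]4c3cc4c(c(OCc5ccccc5)c3OCc5ccccc5)O[C@H](c3ccc(OCc5ccccc5)cc3)[C@H](O6)[C@@H]4OC6(C)C)c1ccc(OCc5ccccc5)c(OCc5ccccc5)c1O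
F5 | step 21 | MB-boronic acid pinacol ester | B1(OC(C)(C)C(C)(C)O1)c3cc4c(c(OCc5ccccc5)c3OCc5ccccc5)O[C@H](c3ccc(OCc5ccccc5)cc3)[C@H](OCc5ccccc5)[C@H]4c3cc4c(c(OCc5ccccc5)c3OCc5ccccc5)O[C@H](c3ccc(OCc5ccccc5)cc3)[C@H](O6)[C@@H]4OC6(C)C
F6 | step 21 | 7,8-bis(benzyloxy)-2H-chromen-2-one | O=c1ccc2ccc(OCc3ccccc3)c(OCc3ccccc3)c2o1
F7 | step 6 | (2S)-7,8-bis(benzyloxy)-2-[4-(benzyloxy)phenyl]-4-(trimethylsilyloxy)-2H-chromene | C[Si](C)(C)OC1=C[C@@H](c2ccc(OCc3ccccc3)cc2)Oc2c1ccc(OCc1ccccc1)c2OCc1ccccc1
F8 | step 6 | (2R,3R)-7,8-bis(benzyloxy)-2-[4-(benzyloxy)phenyl]-3-hydroxychroman-4-one (2,3-trans) | O=C1[C@H](O)[C@@H](c2ccc(OCc3ccccc3)cc2)Oc2c1ccc(OCc1ccccc1)c2OCc1ccccc1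
F9 | step 6 | 2,3-cis 7,8-bis(benzyloxy)-2-[4-(benzyloxy)phenyl]-4-oxochroman-3-yl 4-nitrobenzoate | O=C1[C@@H](OC(=O)c2ccc(cc2)[N+](=O)[O-])[C@@H](c2ccc(OCc3ccccc3)cc2)Oc2c1ccc(OCc1ccccc1)c2OCc1ccccc1
F10 | step 6 | all-cis 7,8-bis(benzyloxy)-2-[4-(benzyloxy)phenyl]-4-hydroxychroman-3-yl 4-nitrobenzoate | O[C@H]1[C@@H](OC(=O)c2ccc(cc2)[N+](=O)[O-])[C@@H](c2ccc(OCc3ccccc3)cc2)Oc2c1ccc(OCc1ccccc1)c2OCc1ccccc1
F11 | step 23 | (4R)-4-MB-8-(trimethylsilyloxy)-3,4,5,6-tetrahydro-2H-chromen-2-one | O=C1C[C@@H](c3cc4c(c(OCc5ccccc5)c3OCc5ccccc5)O[C@H](c3ccc(OCc5ccccc5)cc3)[C@H](OCc5ccccc5)[C@H]4c3cc4c(c(OCc5ccccc5)c3OCc5ccccc5)O[C@H](c3ccc(OCc5ccccc5)cc3)[C@H](O6)[C@@H]4OC6(C)C)C2=C(O1)C(O[Si](C)(C)C)=CCC2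
F12 | step 30 | 3,4-O-isopropylidene acetal (bottom unit) of 45 | Oc1ccc([C@H]2Oc3c(ccc(O)c3O)[C@H](c3cc4c(c(O)c3O)O[C@H](c3ccc(O)cc3)[C@H](O)[C@H]4c3cc4c(c(O)c3O)O[C@H](c3ccc(O)cc3)[C@H](O6)[C@@H]4OC6(C)C)[C@H]2O)cc1
A1 | alternative 1 | C3 boronic ester of the open-chain middle unit on the bottom unit (dicyclohexylethanediol ester) | B7(O[C@@H](C6CCCCC6)[C@H](C6CCCCC6)O7)[C@H](OCc5ccccc5)[C@@H](c3cc4c(c(OCc5ccccc5)c3OCc5ccccc5)O[C@H](c3ccc(OCc5ccccc5)cc3)[C@H](O6)[C@@H]4OC6(C)C)c3ccc(OCc5ccccc5)c(OCc5ccccc5)c3Br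
A2 | alternative 1 | open-chain middle unit as the C2 boronic ester on the bottom unit | C(c5ccccc5)Oc1ccc([C@@H](B7O[C@@H](C6CCCCC6)[C@H](C6CCCCC6)O7)[C@H](OCc5ccccc5)[C@@H](c3cc4c(c(OCc5ccccc5)c3OCc5ccccc5)O[C@H](c3ccc(OCc5ccccc5)cc3)[C@H](O6)[C@@H]4OC6(C)C)c3ccc(OCc5ccccc5)c(OCc5ccccc5)c3Br)cc1
A3 | alternative 2 | trans-epoxide carrying the 2,3-bis(benzyloxy)phenyl ether at C2 and the bottom unit (3,4-carbonate) at C4 | C(c5ccccc5)Oc1ccc([C@@H](Oc2cccc(OCc5ccccc5)c2OCc5ccccc5)[C@@H]2O[C@H]2c3cc4c(c(OCc5ccccc5)c3OCc5ccccc5)O[C@H](c3ccc(OCc5ccccc5)cc3)[C@H](O6)[C@@H]4OC6=O)cc1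
A4 | alternative 2 | protected middle–bottom dimer with free middle C3 hydroxyl (bottom 3,4-carbonate) | C(c5ccccc5)Oc1ccc([C@H]2Oc3c(ccc(OCc5ccccc5)c3OCc5ccccc5)[C@H](c3cc4c(c(OCc5ccccc5)c3OCc5ccccc5)O[C@H](c3ccc(OCc5ccccc5)cc3)[C@H](O6)[C@@H]4OC6=O)[C@H]2O)cc1
A5 | alternative 3 | 2-[mesyloxy(4-pivaloyloxyphenyl)methyl]-6,7-bis(benzyloxy)-3-MB-2,3-dihydrobenzofuran | CC(C)(C)C(=O)Oc1ccc([C@H](OS(C)(=O)=O)[C@H]2Oc3c(ccc(OCc5ccccc5)c3OCc5ccccc5)[C@@H]2c3cc4c(c(OCc5ccccc5)c3OCc5ccccc5)O[C@H](c3ccc(OCc5ccccc5)cc3)[C@H](OCc5ccccc5)[C@H]4c3cc4c(c(OCc5ccccc5)c3OCc5ccccc5)O[C@H](c3ccc(OCc5ccccc5)cc3)[C@H](O6)[C@@H]4OC6(C)C)cc1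
A6 | alternative 3 | protected trimer, top unit as 3-O-acetate and 4′-O-pivalate | CC(C)(C)C(=O)Oc1ccc([C@H]2Oc3c(ccc(OCc5ccccc5)c3OCc5ccccc5)[C@H](c3cc4c(c(OCc5ccccc5)c3OCc5ccccc5)O[C@H](c3ccc(OCc5ccccc5)cc3)[C@H](OCc5ccccc5)[C@H]4c3cc4c(c(OCc5ccccc5)c3OCc5ccccc5)O[C@H](c3ccc(OCc5ccccc5)cc3)[C@H](O6)[C@@H]4OC6(C)C)[C@H]2OC(C)=O)cc1
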